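## Structural features

The target 23 is a germacrane-type cyclodeca-1,5-diene. With the ring atoms numbered C1 to C10 in SMILES order, C1=C2 and C7=C8 are E-trisubstituted alkenes with methyl groups on C1 and C7, and C6, C9 and C10 are methylenes. C3, C4 and C5 are three adjacent stereocentres, all S: C3 bears a free secondary allylic hydroxyl, C4 an isopropyl group, and C5 an oxygen esterified by (E)-4-hydroxycinnamic acid, which is the only link to the benzene ring. Along the ring path C2 to C6 drawn as a zigzag, O3 and the isopropyl group are anti and the isopropyl group and O5 are syn, so the two oxygens are 1,3-anti. The fragile parts are the E,E-1,5-diene in a ten-membered ring (Cope rearrangement on heating, transannular cyclisation in acid), the allylic alcohol, the O3/O5 hydroxy-ester pair (1,3-acyl shift under base), the free phenol and the light-sensitive cinnamate. The real difficulty is to close a ten-membered ring holding two E alkenes while setting three contiguous centres, the middle one (C4) with no heteroatom to direct it. The fifteen skeletal carbons form an all-E farnesyl chain whose C-1 (ring C3) is bonded to its C-10 (ring C4). The saturated isopropyl on C4 beside the hydroxyl on C3 is what a 1,3-hydride shift and hydration leave behind, so the C3–C4 bond, both of its stereocentres and the C3–O bond can come from one cyclisation of a linear diphosphate that already carries the C5 oxygen.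

## Logic of the disconnections

23 is traced to 22 by putting silyl groups on O3 and on the phenol oxygen. The last forward step is then a fluoride desilylation, which spares the diene acid, base and heat. It must be buffered so that the acyl group does not move from O5 to O3.

22 is cut at the ester C–O bond on O5 into 17 and 20. This removes the whole aryl part in one cut, and 20 comes from 18 in one operation. The forward step has to acylate a hindered secondary oxygen next to C4 while O3 and the phenol stay masked.

17 goes back through 16 to 15 by exchanging the silyl group on O3 and the acetyl group on O5. The cyclisation product 15 is formed with O5 acylated and O3 free, so the two oxygens are already differentiated. The demand is that the acetate in 16 is cleaved without loss or migration of the silyl group.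

15 is opened to 14 by cutting C3–C4, removing the C3 hydroxyl, returning the hydrogen on the isopropyl carbon to C3 and placing a diphosphate on C3. This single cut removes the ring, two stereocentres and one C–O bond and leaves a linear all-E chain with one stereocentre. The forward step needs a class 1 synthase that accepts the C5 acetate, closes C3–C4 on the correct faces, shifts hydride and hydrates at C3 and not at C1.

14 is traced through 13 and 12 to 11, that is from the diphosphate to an allylic chloride, an alcohol and a silyl ether. The ionic diphosphate has to be installed last. The displacement must occur at the primary allylic carbon without transposition and with the secondary allylic acetate untouched.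

11 goes back through 10 to 9 by removing the acetyl group and then the carbinol hydrogen. The only stereocentre of the chain then comes from a reagent-controlled ketone reduction. The catalyst must tell the 2-methylpropenyl group from the allylic methylene group.

9 is traced through 8 to 6 and 4 by cutting the bond between the carbonyl carbon (farnesyl C-9) and the allylic methylene (C-8), with the carbonyl masked as a dithiane. This gives a five-carbon and a ten-carbon piece. A dithiane is preferred to an allyl sulfone because its unmasking is a hydrolysis and not an oxidation beside three alkenes. The forward alkylation of 7 must occur at the sulfur-bearing carbon, and the unmasking must be near neutral to keep the skipped enone of 9 unconjugated.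

6 comes from 5 by dithioacetalisation. 4 is traced through 3 and 2 to 1 by bromide-for-hydroxyl exchange, allylic oxidation of the E-methyl group of the distal alkene, and silylation. The oxidation must be selective for that alkene and that methyl group.

20 comes from 18 by silylation of the phenol.

## Other disconnections considered

Alternative 1: The cut removes the C9–C10 ring bond and re-forms a C2–C7 bond, which folds the ring back into the cyclohexanol A1, a 1-vinyl-2-isopropenylcyclohexanol carrying C3, C4 and C5 as ring stereocentres. Forward, the potassium alkoxide of A1 (KH, 18-crown-6) would undergo an anionic oxy-Cope rearrangement through a chair with both alkenyl groups equatorial, and the C7 enolate would be trapped with PhNTf2 as the enol triflate A2. A methyl-for-triflate coupling and exchange of the two ether groups for the free hydroxyl and the ester would follow.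
- In its favour: this is an established ring expansion to E,E-cyclodeca-1,5-dienes, it is driven by enolate formation, it needs no high dilution, and it carries over relative configuration set on a six-membered ring.
- Against it here: A1 needs five contiguous stereocentres, two of which are consumed, including a tertiary carbinol from a face-selective vinyl addition. The C7 methyl is not delivered by the rearrangement. The C7 enolate has a β-silyloxy group at C5 on its other side, so enolate equilibration would invite elimination. The 4-methoxybenzyl group must be removed oxidatively late, beside an electron-rich diene and a cinnamate.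
- Comparison: on mechanism it is the better-founded plan, since its key step is of a known type while the chosen one needs an evolved enzyme. On control of the two alkene geometries it is the equal of the chosen plan. On structure and step economy it is weaker: the chosen cyclisation makes the ring bond, two stereocentres and the hydroxyl at once from a chain eleven steps from commercial materials, while A2 still lacks a carbon and A1 would presumably cost more steps than the whole chosen route.

Alternative 2: The cut is the C6–C7 bond. The acyclic precursor A3 carries a methyl-capped C7≡C8 alkyne at one end and a C5–C6 terminal epoxide at the other, with C3 (silyl ether) and C4 already set. Forward, zerovalent nickel (Ni(cod)2) with Bu3P and Et3B would couple the methyl-bearing alkyne carbon with the epoxide CH2 and add hydrogen to C8 on the same side, giving the ring alcohol A4 with a free O5 hydroxyl.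
- In its favour: ring closure and the E-trisubstituted C7=C8 alkene come from one cis addition. The stereotriad would come from the chiral pool, so absolute configuration does not depend on a catalyst. A4 differs from 17 only in the silyl group on O3, so the endgame would be two steps against four here, and on that point this alternative is better.
- Against it here: intramolecular alkyne–epoxide reductive coupling is known in type only for small rings. This closure places both alkyne carbons inside a ten-membered ring, which requires a strained bridged oxanickelacycle. The two alkyne substituents differ little electronically, so regiochemistry rests on the tether alone. Oligomerisation competes.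
- Comparison: on certainty of absolute configuration and on the endgame it is equal or better. On mechanism it shares the chosen plan's weakness of an undemonstrated ring-forming step, without building two stereocentres in that step. On step economy it is weaker because A3 needs a long acyclic synthesis.

Alternative 3: The cut is the C10–C1 bond between a methylene and an alkene carbon. The precursor A5 has an (E)-alkenyl iodide at C1 and a terminal C9=C10 alkene on a diene, with O3 as a 4-methoxybenzyl ether and O5 as a triethylsilyl ether. Forward, 9-borabicyclo[3.3.1]nonane would hydroborate the terminal alkene with boron on C10, and PdCl2(dppf) with base would couple the alkylborane with the alkenyl iodide to give the ring A6.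
- In its favour: B-alkyl Suzuki–Miyaura coupling is a known reaction class that includes ring closures, and every elementary step is understood. The C1=C2 geometry is fixed in the iodide, and the two oxygens are differentiated from the start.
- Against it here: the terminal alkene is part of a C7=C8–C9=C10 diene, so site-selective hydroboration is not assured. Reductive elimination must close a strained E,E ten-membered ring against β-hydride elimination and oligomerisation. The 4-methoxybenzyl ether again needs oxidative removal at the end. The C3–C4–C5 triad of A5 must be built by acyclic stereocontrol over many steps.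
- Comparison: on mechanistic precedent it is better than the chosen plan, and on alkene geometry it is equal. Its endgame (silyl removal, esterification, ether cleavage) is about the same length. On structure and step economy it is weaker because nothing but the ring bond is made in its key step.

Key step: step 12

Assumption: 14 is drawn as the free acid and handled as its ammonium salt, and a synthase variant that turns over 14 is taken to be reachable by directed evolution. Acyclic intermediates are located by farnesyl numbering (C-1 = ring C3, C-9 = ring C5, C-10 = ring C4) and cyclic ones by ring numbering. The acetoxy carbon of 14 is S and maps unchanged onto C5 of 15.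

## Route

Step 1
Reactants: 1 geraniol
Product: 2 tert-butyl{[(2E)-3,7-dimethylocta-2,6-dien-1-yl]oxy}dimethylsilane (geranyl TBS ether)
Conditions: TBSCl, imidazole, CH2Cl2, 0 °C to rt
Reagents that add atoms: tert-butyldimethylsilyl chloride, CC(C)(C)[Si](C)(C)Cl
Why: Standard silylation of a primary allylic alcohol; the silyl ether masks C-1 through the organolithium, alkylating and hydride steps and is later removable by fluoride beside an acetate.

Step 2
Reactants: 2 geranyl TBS ether
Product: 3 (2E,6E)-8-[(tert-butyldimethylsilyl)oxy]-2,6-dimethylocta-2,6-dien-1-ol
Conditions: SeO2 (cat.), t-BuOOH, salicylic acid (cat.), CH2Cl2, 0 °C to rt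
Reagents that add atoms: selenium dioxide (oxygen carrier), O=[Se]=O; tert-butyl hydroperoxide (terminal oxidant), CC(C)(C)OO
Why: Catalytic SeO2 allylic oxidation (ene reaction then [2,3]-sigmatropic shift) should attack the distal alkene, because the proximal one is deactivated by its allylic oxygen, and should oxidise the methyl group trans to the chain to give the (E)-allylic alcohol; any over-oxidised enal is separated.

Step 3
Reactants: 3 (2E,6E)-8-[(tert-butyldimethylsilyl)oxy]-2,6-dimethylocta-2,6-dien-1-ol
Product: 4 {[(2E,6E)-8-bromo-3,7-dimethylocta-2,6-dien-1-yl]oxy}(tert-butyl)dimethylsilane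
Conditions: CBr4, PPh3, CH2Cl2, 0 °C
Reagents that add atoms: tetrabromomethane, BrC(Br)(Br)Br
Why: Appel bromination converts the primary allylic alcohol into the bromide under neutral conditions without allylic transposition and without touching the silyl ether.

Step 4
Reactants: 5 3-methylbut-2-enal
Product: 6 2-(2-methylprop-1-en-1-yl)-1,3-dithiane
Conditions: HS(CH2)3SH, BF3·OEt2 (cat.), CH2Cl2, −20 to 0 °C
Reagents that add atoms: propane-1,3-dithiol, SCCCS
Why: Lewis-acid-catalysed dithioacetalisation gives the Corey–Seebach acyl anion equivalent; the β,β-disubstitution of the enal and the low temperature disfavour conjugate addition of the thiol.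

Step 5
Reactants: 6 2-(2-methylprop-1-en-1-yl)-1,3-dithiane; 4 {[(2E,6E)-8-bromo-3,7-dimethylocta-2,6-dien-1-yl]oxy}(tert-butyl)dimethylsilane
Product: 8 tert-butyl{[(2E,6E)-3,7-dimethyl-8-[2-(2-methylprop-1-en-1-yl)-1,3-dithian-2-yl]octa-2,6-dien-1-yl]oxy}dimethylsilane, via 2-lithio-2-(2-methylprop-1-en-1-yl)-1,3-dithiane 7 (not isolated)
Conditions: n-BuLi, THF, −78 to −25 °C; then 4, −78 to −20 °C
Reagents that add atoms: none
Why: Corey–Seebach alkylation: the allyl-type anion 7 should react with the primary allylic bromide at the sulfur-bearing carbon, since attack through the other terminus would build a quaternary centre, and direct SN2 displacement at CH2Br keeps the (E)-alkene of 4.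

Step 6
Reactants: 8 the alkylated dithiane
Product: 9 (6E,10E)-12-[(tert-butyldimethylsilyl)oxy]-2,6,10-trimethyldodeca-2,6,10-trien-4-one
Conditions: MeI, CaCO3, MeCN/H2O (9:1), 40 °C
Reagents that add atoms: water, O
Why: S-Methylation turns the dithioacetal into a leaving group and water delivers the ketone (dithiane hydrolysis); the carbonate-buffered medium should keep the C-6 alkene out of conjugation with the new carbonyl and leave the silyl ether intact.

Step 7
Reactants: 9 (6E,10E)-12-[(tert-butyldimethylsilyl)oxy]-2,6,10-trimethyldodeca-2,6,10-trien-4-one
Product: 10 (4S,6E,10E)-12-[(tert-butyldimethylsilyl)oxy]-2,6,10-trimethyldodeca-2,6,10-trien-4-ol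
Conditions: (R)-2-methyl-CBS-oxazaborolidine (0.2 equiv), catecholborane, toluene, −78 °C
Reagents that add atoms: none
Why: Corey–Bakshi–Shibata reduction: the ketone binds the catalyst boron anti to the 2-methylpropenyl group, which acts as the large substituent against the allylic CH2, so hydride should reach the face that gives the (S)-carbinol at C-9 (the future ring C5); catecholborane at −78 °C does not hydroborate the alkenes and favours 1,2- over 1,4-reduction.

Step 8
Reactants: 10 the (S)-alcohol
Product: 11 (4S,6E,10E)-12-[(tert-butyldimethylsilyl)oxy]-2,6,10-trimethyldodeca-2,6,10-trien-4-yl acetate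
Conditions: Ac2O, Et3N, DMAP (cat.), CH2Cl2, 0 °C to rt
Reagents that add atoms: acetic anhydride, CC(=O)OC(C)=O
Why: DMAP-catalysed acetylation of the secondary allylic alcohol occurs at oxygen with retention of the C-9 configuration.

Step 9
Reactants: 11 the silyl ether acetate
Product: 12 (4S,6E,10E)-12-hydroxy-2,6,10-trimethyldodeca-2,6,10-trien-4-yl acetate [(2E,6E,9S)-9-acetoxyfarnesol]
Conditions: HF·pyridine, pyridine, THF, 0 °C to rt
Reagents that add atoms: none
Why: Buffered fluoride cleaves the primary allylic silyl ether; the medium is neither basic nor nucleophilic enough to remove the secondary acetate.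

Step 10
Reactants: 12 (2E,6E,9S)-9-acetoxyfarnesol
Product: 13 (4S,6E,10E)-12-chloro-2,6,10-trimethyldodeca-2,6,10-trien-4-yl acetate
Conditions: NCS, Me2S, CH2Cl2, −40 to 0 °C
Reagents that add atoms: N-chlorosuccinimide, O=C1CCC(=O)N1Cl
Why: Corey–Kim chlorination converts primary allylic alcohols into chlorides through an alkoxysulfonium salt without allylic transposition or E/Z scrambling; the acetate and the alkenes are inert to the reagent.

Step 11
Reactants: 13 the allylic chloride
Product: 14 (2E,6E,9S)-9-acetoxyfarnesyl diphosphate (handled as the ammonium salt)
Conditions: (Bu4N)3HP2O7, MeCN, rt; then Dowex 50W-X8 (NH4+ form), aq. NH4HCO3; C18 chromatography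
Reagents that add atoms: tris(tetrabutylammonium) hydrogen diphosphate, CCCC[N+](CCCC)(CCCC)CCCC.CCCC[N+](CCCC)(CCCC)CCCC.CCCC[N+](CCCC)(CCCC)CCCC.OP(=O)([O-])OP(=O)([O-])[O-]
Why: SN2 displacement of a primary allylic chloride by the soluble diphosphate trianion is the standard entry to prenyl diphosphates; the secondary allylic acetate is not displaced, and bicarbonate buffers are used in place of ammonia to avoid ammonolysis of the acetate.

Step 12
Reactants: 14 (2E,6E,9S)-9-acetoxyfarnesyl diphosphate
Product: 15 (1S,2S,3S,4E,8E)-3-hydroxy-5,9-dimethyl-2-(propan-2-yl)cyclodeca-4,8-dien-1-yl acetate (ring numbering: 3-OH, 4-isopropyl, 5-OAc)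
Conditions: engineered class 1 sesquiterpene synthase (germacra-1(10),4-dien-6-ol synthase lineage), MgCl2 (10 mM), HEPES buffer pH 7.5, DTT, glycerol (10%), 30 °C, pentane overlay
Reagents that add atoms: water, O
Why: Proposed new method: ionisation of the allylic diphosphate, assisted by the magnesium ions held at the aspartate-rich motifs, gives the (2E,6E)-farnesyl cation; its distal alkene attacks C-1 through its less substituted carbon, forming the C3–C4 ring bond and leaving the tertiary isopropyl cation outside the ring, a 1,3-hydride shift from C3 to that cation then gives the allyl cation C3–C2–C1, and active-site water adds at C3. The closest known reaction type is the cyclisation of farnesyl diphosphate by germacradienol synthases, which use the same closure and hydride shift and hydrate the allyl cation either at its tertiary terminus (germacradien-4-ol type) or at its secondary terminus (germacra-1(10),4-dien-6-ol type), together with the known tolerance of sesquiterpene synthases for substituted farnesyl diphosphates; new here is an acyloxy group next to the nucleophilic alkene. The ten-membered ring closes in the 1,10 mode: only C4 of the attacking alkene enters the ring, and the allyl unit reacts at its primary terminus so that C1=C2 stays E inside the ring. C4 is set by the face of the distal alkene that the folded chain presents to C-1, and C3 by the position of the bound water on one face of the planar allyl cation; both are imposed by the active site, and the preset (S)-centre at C5 serves as a recognition element that the site must accommodate. The step needs 1,10- over 1,6-closure, hydride shift over proton loss or capture of the cation by the acetate carbonyl, and hydration at C3 over C1; the E geometry of the proximal alkene excludes direct six-membered closure, the Markovnikov bias of the trisubstituted distal alkene favours bond formation at C-10, and the remaining choices are to be fixed by directed evolution from a 6-ol-type synthase, whose hydration site already matches. The acetate is small, uncharged and stable at pH 7.5, which is why it is carried in place of a free hydroxyl (a competing nucleophile) or the bulky final ester.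

Step 13
Reactants: 15 the hydroxy acetate
Product: 16 (1S,2R,3S,4E,8E)-5,9-dimethyl-2-(propan-2-yl)-3-[(triethylsilyl)oxy]cyclodeca-4,8-dien-1-yl acetate
Conditions: TESCl, imidazole, DMAP (cat.), DMF, 0 °C to rt
Reagents that add atoms: chlorotriethylsilane, CC[Si](CC)(CC)Cl
Why: Silylation of the only free hydroxyl (O3) under mildly basic, non-acidic conditions, which the acid-sensitive diene tolerates; no stereocentre is touched, and the change of the C4 descriptor reflects only the new substituent priority.

Step 14
Reactants: 16 the silyl ether acetate
Product: 17 (1S,2R,3S,4E,8E)-5,9-dimethyl-2-(propan-2-yl)-3-[(triethylsilyl)oxy]cyclodeca-4,8-dien-1-ol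
Conditions: K2CO3, MeOH, 0 °C to rt
Reagents that add atoms: none
Why: Base-catalysed transesterification removes the acetate as methyl acetate; a secondary triethylsilyl ether flanked by C4 and the alkene should survive, and the low temperature limits any O3 to O5 silyl shift.

Step 15
Reactants: 18 (2E)-3-(4-hydroxyphenyl)prop-2-enoic acid
Product: 20 (2E)-3-{4-[(tert-butyldimethylsilyl)oxy]phenyl}prop-2-enoic acid, via bis-silylated coumarate 19 (not isolated)
Conditions: TBSCl, imidazole, DMF, rt; then THF/H2O/AcOH, rt
Reagents that add atoms: tert-butyldimethylsilyl chloride, CC(C)(C)[Si](C)(C)Cl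
Why: Exhaustive silylation followed by selective hydrolysis of the much more labile silyl ester leaves the aryl silyl ether, which is stable to dilute acid.

Step 16
Reactants: 20 (2E)-3-{4-[(tert-butyldimethylsilyl)oxy]phenyl}prop-2-enoic acid; 17 the O5 alcohol
Product: 22 (1S,2R,3S,4E,8E)-5,9-dimethyl-2-(propan-2-yl)-3-[(triethylsilyl)oxy]cyclodeca-4,8-dien-1-yl (2E)-3-{4-[(tert-butyldimethylsilyl)oxy]phenyl}prop-2-enoate, via mixed trichlorobenzoic anhydride 21 (not isolated)
Conditions: 2,4,6-trichlorobenzoyl chloride, Et3N, toluene, rt; then 17, DMAP, toluene, rt to 40 °C
Reagents that add atoms: none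
Why: Yamaguchi esterification: DMAP attacks the less hindered cinnamoyl carbonyl of 21 and the acylpyridinium acylates the hindered secondary O5 with retention at C5; the temperature stays well below that of Cope rearrangement of the diene.

Step 17
Reactants: 22 the bis-silyl ester
Product: 23 (1S,2S,3S,4E,8E)-3-hydroxy-5,9-dimethyl-2-(propan-2-yl)cyclodeca-4,8-dien-1-yl (2E)-3-(4-hydroxyphenyl)prop-2-enoate (target)
Conditions: TBAF, AcOH (1:1), THF, 0 °C to rt
Reagents that add atoms: none
Why: Fluoride cleaves the aryl silyl ether and the secondary triethylsilyl ether in one operation; acetic acid buffering keeps the alkoxide concentration low, so the cinnamate should neither migrate from O5 to O3 nor be cleaved.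

## Compound list

1 | geraniol, (2E)-3,7-dimethylocta-2,6-dien-1-ol | CC(C)=CCC/C(C)=C/CO | starting material
2 | tert-butyl{[(2E)-3,7-dimethylocta-2,6-dien-1-yl]oxy}dimethylsilane | CC(C)=CCC/C(C)=C/CO[Si](C)(C)C(C)(C)C | intermediate
3 | (2E,6E)-8-[(tert-butyldimethylsilyl)oxy]-2,6-dimethylocta-2,6-dien-1-ol | OC/C(C)=C/CC/C(C)=C/CO[Si](C)(C)C(C)(C)C | intermediate
4 | {[(2E,6E)-8-bromo-3,7-dimethylocta-2,6-dien-1-yl]oxy}(tert-butyl)dimethylsilane | BrC/C(C)=C/CC/C(C)=C/CO[Si](C)(C)C(C)(C)C | intermediate
5 | 3-methylbut-2-enal | CC(C)=CC=O | starting material
6 | 2-(2-methylprop-1-en-1-yl)-1,3-dithiane | CC(C)=CC1SCCCS1 | intermediate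
7 | 2-lithio-2-(2-methylprop-1-en-1-yl)-1,3-dithiane | [Li]C1(C=C(C)C)SCCCS1 | intermediate (not isolated)
8 | tert-butyl{[(2E,6E)-3,7-dimethyl-8-[2-(2-methylprop-1-en-1-yl)-1,3-dithian-2-yl]octa-2,6-dien-1-yl]oxy}dimethylsilane | CC(C)=CC1(C/C(C)=C/CC/C(C)=C/CO[Si](C)(C)C(C)(C)C)SCCCS1 | intermediate
9 | (6E,10E)-12-[(tert-butyldimethylsilyl)oxy]-2,6,10-trimethyldodeca-2,6,10-trien-4-one | CC(C)=CC(=O)C/C(C)=C/CC/C(C)=C/CO[Si](C)(C)C(C)(C)C | intermediate
10 | (4S,6E,10E)-12-[(tert-butyldimethylsilyl)oxy]-2,6,10-trimethyldodeca-2,6,10-trien-4-ol | CC(C)=C[C@@H](O)C/C(C)=C/CC/C(C)=C/CO[Si](C)(C)C(C)(C)C | intermediate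
11 | (4S,6E,10E)-12-[(tert-butyldimethylsilyl)oxy]-2,6,10-trimethyldodeca-2,6,10-trien-4-yl acetate | CC(C)=C[C@@H](OC(C)=O)C/C(C)=C/CC/C(C)=C/CO[Si](C)(C)C(C)(C)C | intermediate
12 | (4S,6E,10E)-12-hydroxy-2,6,10-trimethyldodeca-2,6,10-trien-4-yl acetate, (2E,6E,9S)-9-acetoxyfarnesol | CC(C)=C[C@@H](OC(C)=O)C/C(C)=C/CC/C(C)=C/CO | intermediate
13 | (4S,6E,10E)-12-chloro-2,6,10-trimethyldodeca-2,6,10-trien-4-yl acetate | CC(C)=C[C@@H](OC(C)=O)C/C(C)=C/CC/C(C)=C/CCl | intermediate
14 | (2E,6E,9S)-9-acetoxyfarnesyl diphosphate (free acid drawn; ammonium salt handled) | CC(C)=C[C@@H](OC(C)=O)C/C(C)=C/CC/C(C)=C/COP(=O)(O)OP(=O)(O)O | intermediate (precursor of the key step)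
15 | (1S,2S,3S,4E,8E)-3-hydroxy-5,9-dimethyl-2-(propan-2-yl)cyclodeca-4,8-dien-1-yl acetate | C/C1=C\[C@H](O)[C@H](C(C)C)[C@@H](OC(C)=O)C/C(C)=C/CC1 | intermediate (product of the key step)
16 | (1S,2R,3S,4E,8E)-5,9-dimethyl-2-(propan-2-yl)-3-[(triethylsilyl)oxy]cyclodeca-4,8-dien-1-yl acetate | C/C1=C\[C@H](O[Si](CC)(CC)CC)[C@H](C(C)C)[C@@H](OC(C)=O)C/C(C)=C/CC1 | intermediate
17 | (1S,2R,3S,4E,8E)-5,9-dimethyl-2-(propan-2-yl)-3-[(triethylsilyl)oxy]cyclodeca-4,8-dien-1-ol | C/C1=C\[C@H](O[Si](CC)(CC)CC)[C@H](C(C)C)[C@@H](O)C/C(C)=C/CC1 | intermediate
18 | (2E)-3-(4-hydroxyphenyl)prop-2-enoic acid (4-hydroxycinnamic acid) | OC(=O)/C=C/c1ccc(O)cc1 | starting material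
19 | tert-butyldimethylsilyl (2E)-3-{4-[(tert-butyldimethylsilyl)oxy]phenyl}prop-2-enoate | CC(C)(C)[Si](C)(C)OC(=O)/C=C/c1ccc(O[Si](C)(C)C(C)(C)C)cc1 | intermediate (not isolated)
20 | (2E)-3-{4-[(tert-butyldimethylsilyl)oxy]phenyl}prop-2-enoic acid | OC(=O)/C=C/c1ccc(O[Si](C)(C)C(C)(C)C)cc1 | intermediate
21 | (2E)-3-{4-[(tert-butyldimethylsilyl)oxy]phenyl}prop-2-enoic 2,4,6-trichlorobenzoic anhydride | O=C(/C=C/c1ccc(O[Si](C)(C)C(C)(C)C)cc1)OC(=O)c1c(Cl)cc(Cl)cc1Cl | intermediate (not isolated)
22 | (1S,2R,3S,4E,8E)-5,9-dimethyl-2-(propan-2-yl)-3-[(triethylsilyl)oxy]cyclodeca-4,8-dien-1-yl (2E)-3-{4-[(tert-butyldimethylsilyl)oxy]phenyl}prop-2-enoate | C/C1=C\[C@H](O[Si](CC)(CC)CC)[C@H](C(C)C)[C@@H](OC(=O)/C=C/c2ccc(O[Si](C)(C)C(C)(C)C)cc2)C/C(C)=C/CC1 | intermediate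
23 | (1S,2S,3S,4E,8E)-3-hydroxy-5,9-dimethyl-2-(propan-2-yl)cyclodeca-4,8-dien-1-yl (2E)-3-(4-hydroxyphenyl)prop-2-enoate | C/C1=C\[C@H](O)[C@H](C(C)C)[C@@H](OC(=O)/C=C/c2ccc(O)cc2)C/C(C)=C/CC1 | target

## Step count and least certain steps

Total step count: 17. Longest linear sequence: 15 steps (from 1 through steps 1–3, 5–14, 16 and 17 to 23).

**Step 12 (key step, proposed new method).**
- What may go wrong: no turnover, because the acetoxy group does not fit the active site or lowers the nucleophilicity of the distal alkene. Other failure modes are quenching of the farnesyl cation before ring closure, proton loss or capture by the acetate carbonyl in place of the hydride shift, hydration at C1, and closure on the wrong alkene face.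

**Step 5.**
- What may go wrong: alkylation of the ambident anion 7 at its other terminus, or proton transfer in place of substitution, because the anion is delocalised and the bromide is allylic.
- Fallback, setting out from 4 and returning at 9: prenyl phenyl sulfone F1 (from prenyl bromide and sodium benzenesulfinate) is lithiated and alkylated with 4. Sulfone-stabilised prenyl anions alkylate reliably next to sulfur, which gives the sulfone F2. Oxidative desulfonylation (n-BuLi, then bis(trimethylsilyl) peroxide) converts F2 into 9.

**Step 7.**
- What may go wrong: poor facial selectivity, because the two ketone substituents differ little in size, and some conjugate reduction.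
- Fallback, setting out from 9 and returning at 11: Luche reduction (NaBH4, CeCl3·7H2O, MeOH) gives the racemic alcohol F3. Lipase-catalysed acylation with vinyl acetate (Burkholderia cepacia lipase, screened for the (S)-selective preference expected when the 2-methylpropenyl group binds as the medium-sized substituent) delivers 11 directly. The unreacted (R)-alcohol F4 is oxidised back to 9 with Dess–Martin periodinane and recycled.

**Step 11.**
- What may go wrong: hydrolysis or elimination of the allylic chloride, loss of the acetate during ion exchange, and poor recovery of the amphiphilic salt.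
- Fallback, setting out from 12 and returning at 14: direct phosphorylation of the alcohol with trichloroacetonitrile and bis(triethylammonium) hydrogen phosphate in MeCN, followed by ion-exchange separation of the diphosphate from the mono- and triphosphate. No halide intermediate and no new isolated compound is involved (entry F0).

**Step 16.**
- What may go wrong: slow acylation at the hindered O5, giving time for silyl migration from O3 or for loss of the aryl silyl ether.
- Fallback, setting out from 17 and returning at 22: acylation with diethylphosphonoacetic acid (DCC, DMAP), which reacts through a small ketene-type acylating species, gives the phosphonoacetate F5. Horner–Wadsworth–Emmons olefination with 4-[(tert-butyldimethylsilyl)oxy]benzaldehyde under LiCl/DBU in MeCN then builds the (E)-cinnamate on the ring.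

## Further compounds

F1 | step 5 | [(3-methylbut-2-en-1-yl)sulfonyl]benzene (prenyl phenyl sulfone) | CC(C)=CCS(=O)(=O)c1ccccc1
F2 | step 5 | tert-butyl{[(2E,6E)-3,7,11-trimethyl-9-(phenylsulfonyl)dodeca-2,6,10-trien-1-yl]oxy}dimethylsilane (racemic) | CC(C)=CC(C/C(C)=C/CC/C(C)=C/CO[Si](C)(C)C(C)(C)C)S(=O)(=O)c1ccccc1
F3 | step 7 | (6E,10E)-12-[(tert-butyldimethylsilyl)oxy]-2,6,10-trimethyldodeca-2,6,10-trien-4-ol (racemic) | CC(C)=CC(O)C/C(C)=C/CC/C(C)=C/CO[Si](C)(C)C(C)(C)C
F4 | step 7 | (4R,6E,10E)-12-[(tert-butyldimethylsilyl)oxy]-2,6,10-trimethyldodeca-2,6,10-trien-4-ol | CC(C)=C[C@H](O)C/C(C)=C/CC/C(C)=C/CO[Si](C)(C)C(C)(C)C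
F0 | step 11 | none | none
F5 | step 16 | (1S,2R,3S,4E,8E)-5,9-dimethyl-2-(propan-2-yl)-3-[(triethylsilyl)oxy]cyclodeca-4,8-dien-1-yl 2-(diethoxyphosphoryl)acetate | C/C1=C\[C@H](O[Si](CC)(CC)CC)[C@H](C(C)C)[C@@H](OC(=O)CP(=O)(OCC)OCC)C/C(C)=C/CC1
A1 | alternative 1 | 1-ethenyl-5-[(4-methoxybenzyl)oxy]-4-(propan-2-yl)-6-(prop-1-en-2-yl)-3-[(triisopropylsilyl)oxy]cyclohexan-1-ol, vinyl trans to isopropenyl, configuration as in the SMILES | C=C(C)[C@@H]1[C@H](OCc2ccc(OC)cc2)[C@H](C(C)C)[C@@H](O[Si](C(C)C)(C(C)C)C(C)C)C[C@@]1(O)C=C
A2 | alternative 1 | ten-membered diene C7 enol trifluoromethanesulfonate with O3 4-methoxybenzyl and O5 triisopropylsilyl ethers | C/C1=C\[C@H](OCc2ccc(OC)cc2)[C@H](C(C)C)[C@@H](O[Si](C(C)C)(C(C)C)C(C)C)C/C(OS(=O)(=O)C(F)(F)F)=C/CC1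
A3 | alternative 2 | acyclic (E)-enyne epoxide: methyl-capped C7≡C8 alkyne, O3 tert-butyldimethylsilyl ether, C4 isopropyl, C5–C6 terminal epoxide | CC#CCC/C(C)=C/[C@H](O[Si](C)(C)C(C)(C)C)[C@H](C(C)C)[C@@H]1CO1
A4 | alternative 2 | ten-membered (E,E)-diene with free C5 hydroxyl and O3 tert-butyldimethylsilyl ether | C/C1=C\[C@H](O[Si](C)(C)C(C)(C)C)[C@H](C(C)C)[C@@H](O)C/C(C)=C/CC1
A5 | alternative 3 | acyclic (E)-alkenyl iodide with terminal diene, O3 4-methoxybenzyl and O5 triethylsilyl ethers | C/C(I)=C\[C@H](OCc1ccc(OC)cc1)[C@H](C(C)C)[C@@H](O[Si](CC)(CC)CC)C/C(C)=C/C=C
A6 | alternative 3 | ten-membered (E,E)-diene with O3 4-methoxybenzyl and O5 triethylsilyl ethers | C/C1=C\[C@H](OCc2ccc(OC)cc2)[C@H](C(C)C)[C@@H](O[Si](CC)(CC)CC)C/C(C)=C/CC1
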